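## Retrosynthetic overview

1. Last bond, C6–C7: intramolecular Nozaki–Hiyama allylation of an epoxy aldehyde by a 3-(bromomethyl)butenolide. It closes the ten-membered carbocycle (formed last), turns the butenolide into the α-methylene lactone and sets C6 and C7 from C8.
2. Before that, C1=C10: cross-metathesis of two fragments of similar size, epoxy aldehyde fragment A (C1–C6, C15) and bromobutenolide fragment B (C7–C14, tiglate already in place).
3. Fragment A: the cis-epoxide ring, by Sharpless epoxidation of a (Z)-allylic alcohol made by methylcuprate addition to an ynoate.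
4. Fragment B: tiglate alkylation of a symmetric allylic dibromide, Barbier allylation of acrolein, kinetic resolution (C8), then the butenolide ring by esterification and ring-closing metathesis.
5. Ring order: epoxide (A) and butenolide (B) in parallel, then the carbocycle.

Assumption: the SMILES is taken as drawn, i.e. (4S,5R,6S,7S,8S) in germacrane numbering, a cis-4,5-epoxide, a trans-fused 8,12-lactone, a tiglate (E) ester, and a 1(10)-alkene with C2 trans to C9 (CIP Z because C14 carries oxygen).

## Route

**Fragment A**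

Step 1
Reactants: 1 hex-1-en-5-yne; 2 methyl chloroformate
Product: 4 methyl hept-6-en-2-ynoate, via lithium hex-5-en-1-ynide 3 (not isolated)
Conditions: n-BuLi, THF, −78 °C; then 2, −78 → 0 °C
Reagents that add atoms: none
Why: Deprotonation of the terminal alkyne and C-acylation of the lithium acetylide by the chloroformate (acetylide acylation) is fast at −78 °C and leaves the remote alkene untouched.

Step 2
Reactants: 4 methyl hept-6-en-2-ynoate
Product: 6 methyl (2Z)-3-methylhepta-2,6-dienoate, via alkenyl(methyl)cuprate 5 (not isolated)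
Conditions: Me2CuLi (from MeLi, CuI), THF, −78 °C; sat. aq. NH4Cl at −78 °C
Reagents that add atoms: lithium dimethylcuprate, [Li+].C[Cu-]C (made in the flask from methyllithium, [Li]C, and CuI)
Why: Syn-carbocupration (cuprate conjugate addition) of the ynoate puts methyl and copper cis, and protonation at −78 °C with retention gives the (2Z)-enoate with the butenyl chain cis to the ester, the geometry needed for the cis-4,5-epoxide.

Step 3
Reactants: 6 methyl (2Z)-3-methylhepta-2,6-dienoate
Product: 7 (2Z)-3-methylhepta-2,6-dien-1-ol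
Conditions: DIBAL-H (2.2 equiv), CH2Cl2, −78 → 0 °C; aq. Rochelle salt
Reagents that add atoms: none
Why: DIBAL-H reduces the conjugated ester 1,2 to the allylic alcohol without touching either alkene or the Z geometry.

Step 4
Reactants: 7 (2Z)-3-methylhepta-2,6-dien-1-ol
Product: 8 [(2R,3S)-3-(but-3-en-1-yl)-3-methyloxiran-2-yl]methanol
Conditions: Ti(OiPr)4 (10 mol %), D-(−)-diethyl tartrate (12 mol %), t-BuOOH, 4 Å MS, CH2Cl2, −20 °C
Reagents that add atoms: tert-butyl hydroperoxide, CC(C)(C)OO
Why: Sharpless asymmetric epoxidation epoxidises only the allylic-alcohol alkene, and the D-(−)-tartrate complex delivers oxygen to the face that gives (2R,3S), i.e. C5 (R) and C4 (S) of the target, the Z-alkene becoming the cis-epoxide.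

Step 5
Reactants: 8 [(2R,3S)-3-(but-3-en-1-yl)-3-methyloxiran-2-yl]methanol
Product: 9 (2S,3S)-3-(but-3-en-1-yl)-3-methyloxirane-2-carbaldehyde
Conditions: TEMPO (10 mol %), PhI(OAc)2, CH2Cl2, 0 °C → rt
Reagents that add atoms: none
Why: TEMPO/PhI(OAc)2 (oxoammonium) oxidation takes the primary alcohol to the aldehyde under nearly neutral conditions that preserve the epoxide, whose α-carbon cannot epimerise (the descriptor change at C2 is only a CIP priority change).

**Fragment B**

Step 6
Reactants: 10 tiglic acid; 11 3-bromo-2-(bromomethyl)prop-1-ene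
Product: 13 2-(bromomethyl)prop-2-en-1-yl (2E)-2-methylbut-2-enoate, via potassium tiglate 12 (not isolated)
Conditions: K2CO3 (1 equiv), DMF, rt; added to 11 (3 equiv, excess recovered)
Reagents that add atoms: none
Why: SN2 O-alkylation of the carboxylate; the dibromide is symmetric, so SN2 and SN2′ give the same monoester, and the excess suppresses the diester.

Step 7
Reactants: 13 2-(bromomethyl)prop-2-en-1-yl (2E)-2-methylbut-2-enoate; 14 acrolein
Product: 16 (±)-4-hydroxy-2-methylidenehex-5-en-1-yl (2E)-2-methylbut-2-enoate, via allylzinc bromide 15 (not isolated)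
Conditions: Zn dust, THF/sat. aq. NH4Cl, 0 °C
Reagents that add atoms: none
Why: Zinc-mediated Barbier allylation adds 1,2 to acrolein; both termini of the 2-substituted allyl unit are CH2, so regiochemistry is immaterial, and the new carbinol (C8) is formed racemic.

Step 8
Reactants: 16 (±)-4-hydroxy-2-methylidenehex-5-en-1-yl (2E)-2-methylbut-2-enoate
Product: 17 (4S)-4-hydroxy-2-methylidenehex-5-en-1-yl (2E)-2-methylbut-2-enoate
Conditions: Ti(OiPr)4 (15 mol %), D-(−)-diisopropyl tartrate (20 mol %), t-BuOOH (0.6 equiv), 4 Å MS, CH2Cl2, −20 °C; unreacted alcohol recovered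
Reagents that add atoms: none
Why: Sharpless kinetic resolution: with D-(−)-diisopropyl tartrate the (R)-alcohol is epoxidised much faster (to the erythro epoxy alcohol), so the alcohol recovered at about 55–60 % conversion is the (S)-enantiomer, which fixes C8.

Step 9
Reactants: 17 (4S)-4-hydroxy-2-methylidenehex-5-en-1-yl (2E)-2-methylbut-2-enoate; 18 2-(bromomethyl)prop-2-enoic acid
Product: 19 (3S)-5-({[(2E)-2-methylbut-2-enoyl]oxy}methyl)hexa-1,5-dien-3-yl 2-(bromomethyl)prop-2-enoate
Conditions: DCC, DMAP (5 mol %), CH2Cl2, −20 → 0 °C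
Reagents that add atoms: none
Why: Steglich esterification acylates the secondary allylic alcohol with retention at C8; low temperature and only catalytic DMAP limit attack on the allylic bromide.

Step 10
Reactants: 19 (3S)-5-({[(2E)-2-methylbut-2-enoyl]oxy}methyl)hexa-1,5-dien-3-yl 2-(bromomethyl)prop-2-enoate
Product: 20 2-{[(2S)-4-(bromomethyl)-5-oxo-2,5-dihydrofuran-2-yl]methyl}prop-2-en-1-yl (2E)-2-methylbut-2-enoate
Conditions: second-generation Grubbs catalyst (5 mol %), CH2Cl2 (5 mM), 40 °C
Reagents that add atoms: none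
Why: Ring-closing metathesis between the vinyl group and the acrylate closes the five-membered butenolide with loss of ethene; the other 1,1-disubstituted alkene could only give a cyclobutene and stays, and C8 is not involved.

**Coupling and ring closure**

Step 11
Reactants: 9 (2S,3S)-3-(but-3-en-1-yl)-3-methyloxirane-2-carbaldehyde; 20 2-{[(2S)-4-(bromomethyl)-5-oxo-2,5-dihydrofuran-2-yl]methyl}prop-2-en-1-yl (2E)-2-methylbut-2-enoate
Product: 21 (2Z)-2-{[(2S)-4-(bromomethyl)-5-oxo-2,5-dihydrofuran-2-yl]methyl}-5-[(2S,3S)-3-formyl-2-methyloxiran-2-yl]pent-2-en-1-yl (2E)-2-methylbut-2-enoate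
Conditions: second-generation Hoveyda–Grubbs catalyst (10 mol %), 9 (3 equiv), CH2Cl2, 40 °C, argon sparge; geometric isomers separated by chromatography
Reagents that add atoms: none
Why: Olefin cross-metathesis of the terminal alkene of 9 with the 1,1-disubstituted alkene of 20 forms C1=C10 with loss of ethene; the mechanism does not fix the geometry, so the wanted isomer (new chain cis to the smaller acyloxymethyl arm, C2 trans to C9) is expected only as a moderate major product and is isolated by chromatography.

Step 12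
Reactants: 21 (2Z)-2-{[(2S)-4-(bromomethyl)-5-oxo-2,5-dihydrofuran-2-yl]methyl}-5-[(2S,3S)-3-formyl-2-methyloxiran-2-yl]pent-2-en-1-yl (2E)-2-methylbut-2-enoate
Product: 23 (4S,5R,6S,7S,8S)-4,5-epoxy-6-hydroxy-14-tigloyloxygermacra-1(10),11(13)-dien-8,12-olide (target CNP0116446.1), via allylchromium dichloride 22 (not isolated)
Conditions: CrCl2 (10 equiv), THF, rt, syringe-pump addition of 21 (final 1 mM); aqueous work-up
Reagents that add atoms: none
Why: Intramolecular Nozaki–Hiyama (Barbier-type) allylation: the allylchromium adds through its γ-carbon (C7) to the aldehyde in a chair transition state, on the butenolide face anti to the C8–C9 bond (7S, trans-lactone) and with the epoxy substituent of the aldehyde equatorial (6S), closing the ten-membered ring and moving the double bond into the exocyclic methylene.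

## Compound list

1 | hex-1-en-5-yne | C=CCCC#C | starting material
2 | methyl chloroformate | COC(=O)Cl | starting material
3 | lithium hex-5-en-1-yn-1-ide | [Li]C#CCCC=C | intermediate (not isolated)
4 | methyl hept-6-en-2-ynoate | COC(=O)C#CCCC=C | intermediate
5 | lithium [(1E)-1-(methoxycarbonyl)-2-methylhexa-1,5-dien-1-yl](methyl)cuprate (Cu cis to the new methyl) | [Li+].C[Cu-]/C(C(=O)OC)=C(\C)CCC=C | intermediate (not isolated)
6 | methyl (2Z)-3-methylhepta-2,6-dienoate | COC(=O)/C=C(/C)CCC=C | intermediate
7 | (2Z)-3-methylhepta-2,6-dien-1-ol | OC/C=C(/C)CCC=C | intermediate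
8 | [(2R,3S)-3-(but-3-en-1-yl)-3-methyloxiran-2-yl]methanol | C=CCC[C@]1(C)O[C@@H]1CO | intermediate
9 | (2S,3S)-3-(but-3-en-1-yl)-3-methyloxirane-2-carbaldehyde | C=CCC[C@]1(C)O[C@@H]1C=O | intermediate
10 | tiglic acid, (2E)-2-methylbut-2-enoic acid | C/C=C(\C)C(=O)O | starting material
11 | 3-bromo-2-(bromomethyl)prop-1-ene | C=C(CBr)CBr | starting material
12 | potassium (2E)-2-methylbut-2-enoate | [K+].C/C=C(\C)C(=O)[O-] | intermediate (not isolated)
13 | 2-(bromomethyl)prop-2-en-1-yl (2E)-2-methylbut-2-enoate | BrCC(=C)COC(=O)/C(C)=C/C | intermediate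
14 | acrolein (prop-2-enal) | C=CC=O | starting material
15 | bromo{2-[(tigloyloxy)methyl]prop-2-en-1-yl}zinc | Br[Zn]CC(=C)COC(=O)/C(C)=C/C | intermediate (not isolated)
16 | (±)-4-hydroxy-2-methylidenehex-5-en-1-yl (2E)-2-methylbut-2-enoate | C=CC(O)CC(=C)COC(=O)/C(C)=C/C | intermediate
17 | (4S)-4-hydroxy-2-methylidenehex-5-en-1-yl (2E)-2-methylbut-2-enoate | C=C[C@@H](O)CC(=C)COC(=O)/C(C)=C/C | intermediate
18 | 2-(bromomethyl)prop-2-enoic acid | C=C(CBr)C(=O)O | starting material
19 | (3S)-5-({[(2E)-2-methylbut-2-enoyl]oxy}methyl)hexa-1,5-dien-3-yl 2-(bromomethyl)prop-2-enoate | C=C[C@@H](OC(=O)C(=C)CBr)CC(=C)COC(=O)/C(C)=C/C | intermediate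
20 | 2-{[(2S)-4-(bromomethyl)-5-oxo-2,5-dihydrofuran-2-yl]methyl}prop-2-en-1-yl (2E)-2-methylbut-2-enoate | BrCC1=C[C@H](CC(=C)COC(=O)/C(C)=C/C)OC1=O | intermediate
21 | (2Z)-2-{[(2S)-4-(bromomethyl)-5-oxo-2,5-dihydrofuran-2-yl]methyl}-5-[(2S,3S)-3-formyl-2-methyloxiran-2-yl]pent-2-en-1-yl (2E)-2-methylbut-2-enoate | BrCC1=C[C@H](C/C(COC(=O)/C(C)=C/C)=C/CC[C@]2(C)O[C@@H]2C=O)OC1=O | intermediate
22 | allylchromium dichloride of 21 (CrCl2 in place of Br on the butenolide CH2) | Cl[Cr](Cl)CC1=C[C@H](C/C(COC(=O)/C(C)=C/C)=C/CC[C@]2(C)O[C@@H]2C=O)OC1=O | intermediate (not isolated)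
23 | (4S,5R,6S,7S,8S)-4,5-epoxy-6-hydroxy-14-tigloyloxygermacra-1(10),11(13)-dien-8,12-olide, C2 trans to C9 at the ring alkene | C=C1C(=O)O[C@H]2C/C(COC(=O)/C(C)=C/C)=C/CC[C@]3(C)O[C@@H]3[C@@H](O)[C@H]12 | target

## Step count and risks

Total step count: 12.
Longest linear sequence: 7 (steps 6–10, then 11 and 12; the fragment A branch, steps 1–5, then 11 and 12, is equally long).

**Step 11 (cross-metathesis).** This is the weakest step. The 1,1-disubstituted alkene of 20 is hindered, and the two arms on C10 differ little in size, so an E/Z ratio of perhaps 1:1 to 2:1 must be expected and half or more of the material may be lost on separation.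

**Step 12 (macrocyclisation).** Risks are oligomerisation, protonolysis of the allylchromium before ring closure, Lewis-acid damage to the epoxy aldehyde, and attack on the wrong butenolide face (cis-lactone). Fallback: replace the reductive chromium chemistry by a thermal intramolecular allylboration. It sets out from 20. Pd2(dba)3-catalysed borylation with bis(pinacolato)diboron gives the allylboronate F1. Cross-metathesis of the allylboronate F1 with 9, as in step 11, gives the boronate aldehyde F2. Heating the boronate aldehyde F2 in toluene (90 °C, 1 mM) and aqueous work-up closes the ring through the closed chair transition state, with no low-valent metal or Lewis acid present. It comes back at 23.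

**Step 10 (ring-closing metathesis of the 2-(bromomethyl)acrylate, together with its preparation in step 9).** The allylic bromide can be attacked by DMAP during esterification and may shorten catalyst life in the metathesis. Fallback: carry C13 as a silyl ether through the ring closure and introduce bromine last. It sets out from 17. DCC/DMAP esterification with 2-({[tert-butyl(dimethyl)silyl]oxy}methyl)prop-2-enoic acid gives the silyloxymethyl acrylate F3. Ring-closing metathesis (second-generation Grubbs catalyst) gives the silyloxymethyl butenolide F4. HF·pyridine gives the hydroxymethyl butenolide F5, and CBr4/PPh3 converts the hydroxymethyl butenolide F5 into 20, where it rejoins the route.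

## Further compounds

F1 | step 12 | 2-{[(2S)-5-oxo-4-[(4,4,5,5-tetramethyl-1,3,2-dioxaborolan-2-yl)methyl]-2,5-dihydrofuran-2-yl]methyl}prop-2-en-1-yl (2E)-2-methylbut-2-enoate | CC1(C)OB(CC2=C[C@H](CC(=C)COC(=O)/C(C)=C/C)OC2=O)OC1(C)C
F2 | step 12 | (2Z)-5-[(2S,3S)-3-formyl-2-methyloxiran-2-yl]-2-{[(2S)-5-oxo-4-[(4,4,5,5-tetramethyl-1,3,2-dioxaborolan-2-yl)methyl]-2,5-dihydrofuran-2-yl]methyl}pent-2-en-1-yl (2E)-2-methylbut-2-enoate | CC1(C)OB(CC2=C[C@H](C/C(COC(=O)/C(C)=C/C)=C/CC[C@]3(C)O[C@@H]3C=O)OC2=O)OC1(C)C
F3 | step 10 | (3S)-5-({[(2E)-2-methylbut-2-enoyl]oxy}methyl)hexa-1,5-dien-3-yl 2-({[tert-butyl(dimethyl)silyl]oxy}methyl)prop-2-enoate | C=C[C@@H](OC(=O)C(=C)CO[Si](C)(C)C(C)(C)C)CC(=C)COC(=O)/C(C)=C/C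
F4 | step 10 | 2-{[(2S)-4-({[tert-butyl(dimethyl)silyl]oxy}methyl)-5-oxo-2,5-dihydrofuran-2-yl]methyl}prop-2-en-1-yl (2E)-2-methylbut-2-enoate | CC(C)(C)[Si](C)(C)OCC1=C[C@H](CC(=C)COC(=O)/C(C)=C/C)OC1=O
F5 | step 10 | 2-{[(2S)-4-(hydroxymethyl)-5-oxo-2,5-dihydrofuran-2-yl]methyl}prop-2-en-1-yl (2E)-2-methylbut-2-enoate | OCC1=C[C@H](CC(=C)COC(=O)/C(C)=C/C)OC1=O
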